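**Retrosynthetic overview**
1. Rings: the lactone ring is bought with coumarin 1 and kept in lactone 2 as a lock on one phenol oxygen; ring B arrives with propiolate 3; ring C (the pyranone) is the only ring built, and it is built last.
2. Key disconnection: the O1–C2 aryl vinyl ether bond of ring C (vinyl ether 4 ⇒ 2 + 3). With the ether on the 7-oxygen of 2, acylation at either free ortho carbon (lactones 5 and 6, C4–C4a bond) can only give the 6-substituted flavone, and both lactones open to one acid, 7.
3. Stereocentre: the C4–H bond of 2, by enantioselective hydrogenation of 1; no later step touches it.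
4. End game: O-demethylation of 7 gives the target 8.

Assumption: 1 and 3 are bought as catalogue compounds, and the ligand antipode in step 1 is the one that a two-run screen shows to give the 4R lactone.

Step 1
Reactants: 1 5,7-dihydroxy-4-phenyl-2H-chromen-2-one (5,7-dihydroxy-4-phenylcoumarin)
Product: 2 (4R)-5,7-dihydroxy-4-phenyl-3,4-dihydro-2H-chromen-2-one
Conditions: H2 (50 bar), [Ir(cod)(L)][B(C6H3(CF3)2)4] (2 mol%; L = ThrePHOX-type phosphinite–oxazoline, antipode giving 4R), CF3CH2OH/CH2Cl2 1:1, 40 °C
Reagents that add atoms: none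
Why: Proposed new method: enantioselective H2 addition to an unprotected 5,7-dihydroxy-4-arylcoumarin with a cationic iridium N,P catalyst, not yet shown for this substrate class; the ring-locked trisubstituted C3=C4 bond (one alkene geometry only, C3–H as the small group) binds the iridium dihydride with the 4-phenyl ring, twisted out of plane by the peri 5-OH, in the open quadrant of the ligand, migratory insertion then delivers hydride to one face of C4 and sets the only stereocentre (4R with the chosen antipode), while the non-coordinating fluoro-alcohol medium dissolves the bis-phenol and keeps the phenols protonated and off the metal; closest known reaction type: iridium N,P-catalysed asymmetric hydrogenation of β,β-diaryl acrylates and 4-aryl-2H-chromenes, and copper hydride 1,4-reduction of O-protected 4-arylcoumarins.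

Step 2
Reactants: 2 (4R)-5,7-dihydroxy-4-phenyl-3,4-dihydro-2H-chromen-2-one; 3 ethyl 3-(4-methoxyphenyl)prop-2-ynoate (1.0 equiv)
Product: 4 ethyl (2Z)-3-{[(4R)-5-hydroxy-2-oxo-4-phenyl-3,4-dihydro-2H-chromen-7-yl]oxy}-3-(4-methoxyphenyl)prop-2-enoate
Conditions: K2CO3 (20 mol%), dry DMF, 70 °C
Reagents that add atoms: none
Why: Oxa-Michael addition (first stage of the Ruhemann flavone synthesis): the phenoxide of the unhindered 7-OH (the 5-OH is screened by the peri C4–H/phenyl group) adds anti across the ynoate to form the O1–C2 bond of ring C, which fixes the flavone regiochemistry because both carbons ortho to this oxygen lead to the 6-substituted skeleton; no stereocentre is formed, C4 is not acidic, the lactone survives catalytic carbonate in dry DMF, and the alkene geometry is inconsequential because it equilibrates in the acid of step 3.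

Step 3
Reactants: 4 ethyl (2Z)-3-{[(4R)-5-hydroxy-2-oxo-4-phenyl-3,4-dihydro-2H-chromen-7-yl]oxy}-3-(4-methoxyphenyl)prop-2-enoate
Product: 7 (3R)-3-[5,7-dihydroxy-2-(4-methoxyphenyl)-4-oxo-4H-chromen-6-yl]-3-phenylpropanoic acid, via linear lactone flavone 5 (not isolated), via angular lactone flavone 6 (not isolated)
Conditions: Eaton's reagent (P2O5 in MeSO3H) as solvent, 45 °C; then ice, aq NaOH to pH 13, THF, 0 → 23 °C; then aq HCl to pH 3, 0 °C
Reagents that add atoms: sodium hydroxide, [Na+].[OH-]
Why: Intramolecular Friedel–Crafts acylation (Ruhemann ring closure) followed by lactone saponification: in P2O5/MeSO3H the ester is activated as an acylium equivalent that attacks the phloroglucinol-type ring at C6 or C8 of the chromanone to close ring C as lactone 5 or 6, aqueous NaOH then opens either aryl lactone (the flavone, the methyl ether and the benzylic C–H stereocentre are inert under these brief cold conditions), and both converge on the single acid 7.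

Step 4
Reactants: 7 (3R)-3-[5,7-dihydroxy-2-(4-methoxyphenyl)-4-oxo-4H-chromen-6-yl]-3-phenylpropanoic acid
Product: 8 (3R)-3-[5,7-dihydroxy-2-(4-hydroxyphenyl)-4-oxo-4H-chromen-6-yl]-3-phenylpropanoic acid
Conditions: BBr3 (6 equiv), CH2Cl2, −78 → 23 °C; then H2O, aq NaOH to pH 12, 0 °C, 15 min; then aq HCl to pH 3
Reagents that add atoms: none
Why: BBr3 O-demethylation of the aryl methyl ether: bromide attacks the methyl group of the boron-complexed 4'-methoxy oxygen (SN2), the anhydrous low-temperature Lewis-acid conditions avoid the hot protic-acid ring opening and re-closure of ring C (Wessely–Moser isomerisation to the 8-substituted flavone), the short cold NaOH work-up hydrolyses boron esters and keeps the propanoic acid open, and the stereocentre is untouched.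

**Compound list**
1 | 5,7-dihydroxy-4-phenyl-2H-chromen-2-one | O=c1cc(-c2ccccc2)c2c(O)cc(O)cc2o1 | starting material
2 | (4R)-5,7-dihydroxy-4-phenyl-3,4-dihydro-2H-chromen-2-one | O=C1C[C@H](c2ccccc2)c2c(O)cc(O)cc2O1 | intermediate
3 | ethyl 3-(4-methoxyphenyl)prop-2-ynoate | CCOC(=O)C#Cc1ccc(OC)cc1 | starting material
4 | ethyl (2Z)-3-{[(4R)-5-hydroxy-2-oxo-4-phenyl-3,4-dihydro-2H-chromen-7-yl]oxy}-3-(4-methoxyphenyl)prop-2-enoate | CCOC(=O)/C=C(\Oc1cc(O)c2[C@@H](c3ccccc3)CC(=O)Oc2c1)c1ccc(OC)cc1 | intermediate
5 | (6R)-5-hydroxy-2-(4-methoxyphenyl)-6-phenyl-6,7-dihydro-4H,8H-pyrano[3,2-g]chromene-4,8-dione (linear lactone flavone, lactone on the flavone 7-oxygen) | COc1ccc(cc1)-c1cc(=O)c2c(O)c3[C@@H](c4ccccc4)CC(=O)Oc3cc2o1 | intermediate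
6 | (4R)-5-hydroxy-8-(4-methoxyphenyl)-4-phenyl-3,4-dihydro-2H,10H-pyrano[2,3-f]chromene-2,10-dione (angular lactone flavone, lactone on the flavone 5-oxygen) | COc1ccc(cc1)-c1cc(=O)c2c3OC(=O)C[C@H](c4ccccc4)c3c(O)cc2o1 | intermediate
7 | (3R)-3-[5,7-dihydroxy-2-(4-methoxyphenyl)-4-oxo-4H-chromen-6-yl]-3-phenylpropanoic acid | COc1ccc(cc1)-c1cc(=O)c2c(O)c([C@H](CC(=O)O)c3ccccc3)c(O)cc2o1 | intermediate
8 | (3R)-3-[5,7-dihydroxy-2-(4-hydroxyphenyl)-4-oxo-4H-chromen-6-yl]-3-phenylpropanoic acid | O=C(O)C[C@H](c1ccccc1)c1c(O)cc2oc(-c3ccc(O)cc3)cc(=O)c2c1O | target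

Total step count: 4. Longest linear sequence: 4.

**Three steps most likely to fail**

Step 1 (the new hydrogenation: the electron-rich, phenol-bearing lactone may react slowly or with low ee). The fallback uses known chemistry, sets out from 1 and comes back at 2. Compound 1 is hydrogenated over Pd/C (H2, 5 bar, AcOH, 60 °C) to racemic 5,7-dihydroxy-4-phenyl-3,4-dihydro-2H-chromen-2-one F1. The enantiomers are separated by preparative chromatography on an amylose tris(3,5-dimethylphenylcarbamate) chiral phase. The 4R enantiomer is 2, and (4S)-5,7-dihydroxy-4-phenyl-3,4-dihydro-2H-chromen-2-one F2 is set aside.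

Step 2 (site selectivity of the 7-OH over the 5-OH, and O- versus C-addition of the ambident phenoxide; an ether on the 5-oxygen would lead to the 8-substituted flavone). The fallback sets out from 2 and comes back at 7, and it builds ring C in the opposite bond order by a Mentzer-type thermal condensation. Compound 2 is heated neat with ethyl 3-(4-methoxyphenyl)-3-oxopropanoate (240 °C, microwave). The aroylketene formed by loss of ethanol C-acylates C8 or C6 to give (4R)-5,7-dihydroxy-8-[3-(4-methoxyphenyl)-3-oxopropanoyl]-4-phenyl-3,4-dihydro-2H-chromen-2-one F3 or (4R)-5,7-dihydroxy-6-[3-(4-methoxyphenyl)-3-oxopropanoyl]-4-phenyl-3,4-dihydro-2H-chromen-2-one F4. These cyclodehydrate onto the free 7-hydroxyl to 6 and 5, and the crude melt is opened with aq NaOH and acidified as in step 3 to give 7. The only leak is closure of F4 onto the hindered 5-hydroxyl.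

Step 4 (BBr3 on the free hydroxy acid: poor solubility, boron-mediated lactonisation, incomplete cleavage). The fallback sets out from 4 and comes back at 8, and it changes the order of events so that the acid is liberated last. The Eaton's reagent ring closure of 4 is quenched with water only, and the mixture of lactones 5 and 6 is isolated. BBr3 in CH2Cl2 then gives (6R)-5-hydroxy-2-(4-hydroxyphenyl)-6-phenyl-6,7-dihydro-4H,8H-pyrano[3,2-g]chromene-4,8-dione F5 and (4R)-5-hydroxy-8-(4-hydroxyphenyl)-4-phenyl-3,4-dihydro-2H,10H-pyrano[2,3-f]chromene-2,10-dione F6. Cold aq NaOH followed by acidification to pH 3 opens both to 8.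

**Further compounds**
F1 | step 1 | racemic 5,7-dihydroxy-4-phenyl-3,4-dihydro-2H-chromen-2-one | O=C1CC(c2ccccc2)c2c(O)cc(O)cc2O1
F2 | step 1 | (4S)-5,7-dihydroxy-4-phenyl-3,4-dihydro-2H-chromen-2-one | O=C1C[C@@H](c2ccccc2)c2c(O)cc(O)cc2O1
F3 | step 2 | (4R)-5,7-dihydroxy-8-[3-(4-methoxyphenyl)-3-oxopropanoyl]-4-phenyl-3,4-dihydro-2H-chromen-2-one | COc1ccc(cc1)C(=O)CC(=O)c1c(O)cc(O)c2c1OC(=O)C[C@@H]2c1ccccc1
F4 | step 2 | (4R)-5,7-dihydroxy-6-[3-(4-methoxyphenyl)-3-oxopropanoyl]-4-phenyl-3,4-dihydro-2H-chromen-2-one | COc1ccc(cc1)C(=O)CC(=O)c1c(O)cc2OC(=O)C[C@H](c3ccccc3)c2c1O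
F5 | step 4 | (6R)-5-hydroxy-2-(4-hydroxyphenyl)-6-phenyl-6,7-dihydro-4H,8H-pyrano[3,2-g]chromene-4,8-dione | Oc1ccc(cc1)-c1cc(=O)c2c(O)c3[C@@H](c4ccccc4)CC(=O)Oc3cc2o1
F6 | step 4 | (4R)-5-hydroxy-8-(4-hydroxyphenyl)-4-phenyl-3,4-dihydro-2H,10H-pyrano[2,3-f]chromene-2,10-dione | Oc1ccc(cc1)-c1cc(=O)c2c3OC(=O)C[C@H](c4ccccc4)c3c(O)cc2o1
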